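**Strategy.** Everything rests on opening the trans-fused γ-lactone (ring O6–C12–C11–C7–C6) at O6–C12 and reading C6 as a ketone whose neighbour C7 is enolisable. One Ru-catalysed dynamic kinetic transfer hydrogenation of a racemic β-furyl α-keto ester carrying a mixed methyl/tert-butyl malonate reduces C6, funnels both C7 enantiomers into one and lactonises onto the methyl ester, giving the all-trans lactone. The furan then becomes C8; an eight-carbon bis-allyl ketal (C2 from TosMIC) is attached at C8 by indium allylation and at C5 by Ni/Cr ring closure, and ketal hydrolysis delivers the C2–O–C5 hemiketal.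

Key step: step 3

Assumption: atom labels follow germacrane numbering (ring C1–C10, lactone carbons C11–C13, C14 on C10, C15 on C4); the ligand enantiomer for the transfer hydrogenation is chosen to deliver the needed lactone.

Step 1
Reactants: 1 furfural; 2 tert-butyl methyl malonate
Product: 3 tert-butyl methyl 2-(furan-2-ylmethylidene)propanedioate (E/Z mixture)
Conditions: piperidine (cat.), AcOH (cat.), toluene, reflux, Dean–Stark
Reagents that add atoms: none
Why: Knoevenagel condensation of the non-enolisable aldehyde with the malonate under amine/acid catalysis with azeotropic water removal; the E/Z ratio of 3 is irrelevant because the alkene is consumed in step 2.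

Step 2
Reactants: 3 alkylidene malonate; 4 ethyl glyoxylate
Product: 5 racemic keto triester 1-tert-butyl 3-methyl 2-[3-ethoxy-1-(furan-2-yl)-2,3-dioxopropyl]propanedioate
Conditions: 6,7-dihydro-2-(pentafluorophenyl)-5H-pyrrolo[2,1-c][1,2,4]triazol-2-ium tetrafluoroborate (20 mol %), iPr2NEt, MgSO4, CCl4, 0 °C to rt
Reagents that add atoms: none
Why: Stetter reaction: the triazolylidene carbene turns the glyoxylate aldehyde into an acyl-anion equivalent that adds in 1,4-fashion to the doubly activated alkylidene malonate and forms C6–C7, the new C7 centre being left racemic on purpose.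

Step 3
Reactants: 5 racemic keto triester
Product: 7 all-trans lactone 4-tert-butyl 2-ethyl (2S,3S,4S)-3-(furan-2-yl)-5-oxooxolane-2,4-dicarboxylate, via hydroxy triester 6 (not isolated)
Conditions: RuCl(p-cymene)(TsDPEN) (2 mol %, using the enantiomer that gives the (2S,3S,4S) lactone), HCO2H/Et3N (5:2), DMF, 70 °C
Reagents that add atoms: none
Why: The Ru hydride/amine complex generated from formate transfers hydride and proton to the C6 ketone through the usual outer-sphere six-membered transition state, while C7–H, acidified by the adjacent ketone and the furan, exchanges through the enol in the amine–formate medium so that the two C7 enantiomers of 5 interconvert faster than either is reduced. The closest known reaction type is the dynamic kinetic asymmetric transfer hydrogenation of β-aryl α-keto esters with spontaneous lactonisation to γ-butyrolactones. The C6 hydroxyl of 6 then attacks the malonate methyl ester in a 5-exo-trig acyl substitution (loss of methanol) that closes the lactone ring O6–C12–C11–C7–C6, the tert-butyl ester being too hindered to compete. C6 is set by the chiral catalyst (hydride to one carbonyl face), C7 by the catalyst's preference for the matched enantiomer of the racemising ketone, and C11 by thermodynamic epimerisation of the malonyl position to the all-trans ring. The step needs enantioface selection, selection between the C7 enantiomers and regioselective lactonisation; the first two are secured by catalyst–substrate matching on a rapidly racemising C7, the last by the methyl/tert-butyl difference built into the malonate.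

Step 4
Reactants: 7 all-trans lactone
Product: 8 C8 acid (2S,3S,4S)-4-(tert-butoxycarbonyl)-2-(ethoxycarbonyl)-5-oxooxolane-3-carboxylic acid
Conditions: RuCl3·xH2O (5 mol %), NaIO4, CCl4/MeCN/H2O, rt
Reagents that add atoms: sodium periodate [Na+].[O-]I(=O)(=O)=O; water O
Why: Oxidative degradation of the electron-rich furan by catalytic RuO4 (regenerated by periodate) leaves only its ipso carbon as the C8 carboxylic acid, while esters, lactone and the three stereocentres are untouched.

Step 5
Reactants: 8 C8 acid
Product: 9 C8 primary alcohol 4-tert-butyl 2-ethyl (2S,3R,4S)-3-(hydroxymethyl)-5-oxooxolane-2,4-dicarboxylate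
Conditions: BH3·SMe2, THF, 0 °C to rt; MeOH quench
Reagents that add atoms: none
Why: Borane reduces the free carboxylic acid (through an acyloxyborane) much faster than esters or the lactone, giving the C8 primary alcohol chemoselectively.

Step 6
Reactants: 9 C8 primary alcohol
Product: 10 C8 aldehyde 4-tert-butyl 2-ethyl (2S,3S,4S)-3-formyl-5-oxooxolane-2,4-dicarboxylate
Conditions: Dess–Martin periodinane, CH2Cl2, 0 °C to rt; used crude
Reagents that add atoms: none
Why: Dess–Martin oxidation works without base, so the new C8 aldehyde neither epimerises at C7 nor eliminates the lactone oxygen from C6.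

Step 7
Reactants: 11 TosMIC (p-toluenesulfonylmethyl isocyanide); 12 2,3-dibromoprop-1-ene
Product: 13 monoalkylated TosMIC 1-[(3-bromo-1-isocyanobut-3-en-1-yl)sulfonyl]-4-methylbenzene (racemic)
Conditions: Bu4NI (cat.), 40% aq. NaOH, CH2Cl2, 0 °C
Reagents that add atoms: none
Why: Phase-transfer C-alkylation of the TosMIC carbanion by SN2 displacement of the allylic bromide (the vinylic bromide is inert) places C3, C4 and C15 on the future C2.

Step 8
Reactants: 13 monoalkylated TosMIC; 14 3-chloro-2-(chloromethyl)prop-1-ene
Product: 16 2-bromo-6-(chloromethyl)hepta-1,6-dien-4-one, via dialkylated isocyanide 15 (not isolated)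
Conditions: NaH, DMSO/Et2O, 14 (4 equiv), rt; then conc. HCl, Et2O/CH2Cl2, 0 °C
Reagents that add atoms: water O
Why: Second C-alkylation of the TosMIC carbon (excess dichloride suppresses double displacement) followed by acid hydrolysis of the α-sulfonyl isocyanide (van Leusen ketone synthesis) reveals the C2 carbonyl flanked by both allylic arms.

Step 9
Reactants: 16 dienone
Product: 17 ketal fragment 2-(2-bromoprop-2-en-1-yl)-2-[2-(chloromethyl)prop-2-en-1-yl]-1,3-dioxolane
Conditions: 1,2-bis(trimethylsilyloxy)ethane, TMSOTf (cat.), CH2Cl2, −78 to −20 °C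
Reagents that add atoms: 1,2-bis(trimethylsilyloxy)ethane C[Si](C)(C)OCCO[Si](C)(C)C
Why: Silyl-triflate-catalysed ketalisation with the bis-silyl glycol at low temperature masks the C2 ketone without moving either β,γ-double bond into conjugation.

Step 10
Reactants: 10 C8 aldehyde; 17 ketal fragment
Product: 18 (8S)-homoallylic alcohol
Conditions: indium powder (In), NaI (cat.), 17 (1.5 equiv), DMF, rt
Reagents that add atoms: none
Why: Barbier-type allylindium addition (Finkelstein-activated allyl chloride; the 2-substituted allyl unit has equivalent termini, and vinyl bromide, ketal and malonyl C–H are tolerated) forms C8–C9, with Felkin–Anh attack anti to the C7–C6 bond, which keeps the carbonyl oxygen away from O6, expected to favour the 8S carbinol.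

Step 11
Reactants: 18 (8S)-homoallylic alcohol; 19 tigloyl chloride
Product: 20 C8 tiglate
Conditions: pyridine, DMAP (cat.), CH2Cl2, 0 °C to rt
Reagents that add atoms: none
Why: DMAP-catalysed acylation of the secondary C8 alcohol by the acid chloride proceeds with retention and installs the tiglate, which also protects O8 for the rest of the route; pyridine is too weak a base to enolise the malonyl position appreciably.

Step 12
Reactants: 20 C8 tiglate
Product: 21 C5 primary alcohol
Conditions: NaBH4, EtOH/THF, 0 °C
Reagents that add atoms: none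
Why: Borohydride reduction is selective for the ethyl ester activated by the adjacent lactone oxygen, whereas the lactone and tert-butyl ester are shielded as the malonyl enolate and by steric bulk and the tiglate is a poor acceptor at 0 °C.

Step 13
Reactants: 21 C5 primary alcohol
Product: 23 C11 carboxylic acid, via silyl ester 22 (not isolated)
Conditions: TMSOTf (4 equiv), 2,6-lutidine, CH2Cl2, 0 °C; then aq. citric acid/THF
Reagents that add atoms: trimethylsilyl triflate C[Si](C)(C)OS(=O)(=O)C(F)(F)F (silyl groups of intermediate 22 only)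
Why: Silyl triflate converts the tert-butyl ester into the silyl ester with loss of isobutene under non-protic conditions that spare the ketal, the 1,1-disubstituted alkenes and the tiglate, and aqueous work-up hydrolyses both silyl groups.

Step 14
Reactants: 23 C11 carboxylic acid; 24 formaldehyde
Product: 26 α-methylene lactone, via Mannich adduct 25 (not isolated)
Conditions: 37% aq. HCHO, Et2NH, AcOH/NaOAc buffer, THF, rt to 50 °C
Reagents that add atoms: diethylamine CCNCC (aminomethyl group of intermediate 25 only)
Why: Decarboxylative Mannich methylenation: the malonic half-acid adds to the iminium ion from formaldehyde and diethylamine and the adduct fragments with loss of CO2 and amine to the C11=C13 exo-methylene, which removes the C11 stereocentre.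

Step 15
Reactants: 26 α-methylene lactone
Product: 27 C5 aldehyde
Conditions: Dess–Martin periodinane, CH2Cl2, 0 °C to rt; used crude
Reagents that add atoms: none
Why: Dess–Martin oxidation of the primary alcohol gives the C5 aldehyde under neutral conditions that leave the α-methylene lactone, tiglate and ketal intact and do not epimerise C6.

Step 16
Reactants: 27 C5 aldehyde
Product: 28 macrocyclic (5S)-alcohol ketal
Conditions: CrCl2 (8 equiv), NiCl2 (2 mol %), DMSO/THF (3:1), 2 mM, slow addition, rt
Reagents that add atoms: none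
Why: Intramolecular Nozaki–Hiyama–Kishi coupling (Ni-catalysed formation of the C4 alkenylchromium and its chemoselective addition to the aldehyde) forges C4–C5 and the 10-membered ring; with the C6–O6 bond anti to the incoming alkenyl group (polar Felkin–Anh) and the short tether through C7–C8 forcing that group to flank C7, the 5,6-syn (5S) carbinol is expected.

Step 17
Reactants: 28 macrocyclic (5S)-alcohol ketal
Product: 29 CNP0307443.2
Conditions: PPTS, acetone/H2O (10:1), 45 °C
Reagents that add atoms: water O
Why: Acid-catalysed ketal hydrolysis, assisted by transketalisation with the C5 hydroxyl, releases the C2 ketone, which is trapped at once by O5 as the five-membered bridged hemiketal; C2 forms as the single 2S isomer because the oxygen bridge can only span C2 and C5 cis.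

**Compound list** (A = (1S)-3-{[2-(2-bromoprop-2-en-1-yl)-1,3-dioxolan-2-yl]methyl}-1-{[(2E)-2-methylbut-2-enoyl]oxy}but-3-en-1-yl)

1 | furfural (furan-2-carbaldehyde) | O=Cc1ccco1 | starting material
2 | tert-butyl methyl malonate | COC(=O)CC(=O)OC(C)(C)C | starting material
3 | tert-butyl methyl 2-(furan-2-ylmethylidene)propanedioate (E/Z mixture) | COC(=O)C(=Cc1ccco1)C(=O)OC(C)(C)C | intermediate
4 | ethyl glyoxylate | CCOC(=O)C=O | starting material
5 | 1-tert-butyl 3-methyl 2-[3-ethoxy-1-(furan-2-yl)-2,3-dioxopropyl]propanedioate (racemic, both malonate epimers) | CCOC(=O)C(=O)C(c1ccco1)C(C(=O)OC)C(=O)OC(C)(C)C | intermediate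
6 | 1-tert-butyl 3-ethyl 1-methyl (2S,3S)-2-(furan-2-yl)-3-hydroxypropane-1,1,3-tricarboxylate (hydroxy triester, both malonate epimers) | CCOC(=O)[C@@H](O)[C@@H](c1ccco1)C(C(=O)OC)C(=O)OC(C)(C)C | intermediate
7 | 4-tert-butyl 2-ethyl (2S,3S,4S)-3-(furan-2-yl)-5-oxooxolane-2,4-dicarboxylate (all-trans lactone) | CCOC(=O)[C@H]1OC(=O)[C@@H](C(=O)OC(C)(C)C)[C@@H]1c1ccco1 | intermediate
8 | (2S,3S,4S)-4-(tert-butoxycarbonyl)-2-(ethoxycarbonyl)-5-oxooxolane-3-carboxylic acid | CCOC(=O)[C@H]1OC(=O)[C@@H](C(=O)OC(C)(C)C)[C@@H]1C(=O)O | intermediate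
9 | 4-tert-butyl 2-ethyl (2S,3R,4S)-3-(hydroxymethyl)-5-oxooxolane-2,4-dicarboxylate | CCOC(=O)[C@H]1OC(=O)[C@@H](C(=O)OC(C)(C)C)[C@@H]1CO | intermediate
10 | 4-tert-butyl 2-ethyl (2S,3S,4S)-3-formyl-5-oxooxolane-2,4-dicarboxylate | CCOC(=O)[C@H]1OC(=O)[C@@H](C(=O)OC(C)(C)C)[C@@H]1C=O | intermediate
11 | TosMIC (p-toluenesulfonylmethyl isocyanide) | Cc1ccc(cc1)S(=O)(=O)C[N+]#[C-] | starting material
12 | 2,3-dibromoprop-1-ene | C=C(Br)CBr | starting material
13 | 1-[(3-bromo-1-isocyanobut-3-en-1-yl)sulfonyl]-4-methylbenzene (racemic) | Cc1ccc(cc1)S(=O)(=O)C(CC(Br)=C)[N+]#[C-] | intermediate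
14 | 3-chloro-2-(chloromethyl)prop-1-ene | C=C(CCl)CCl | starting material
15 | 1-{[2-bromo-6-(chloromethyl)-4-isocyanohepta-1,6-dien-4-yl]sulfonyl}-4-methylbenzene (racemic) | Cc1ccc(cc1)S(=O)(=O)C(CC(Br)=C)(CC(=C)CCl)[N+]#[C-] | intermediate
16 | 2-bromo-6-(chloromethyl)hepta-1,6-dien-4-one | C=C(Br)CC(=O)CC(=C)CCl | intermediate
17 | 2-(2-bromoprop-2-en-1-yl)-2-[2-(chloromethyl)prop-2-en-1-yl]-1,3-dioxolane | C=C(Br)CC1(CC(=C)CCl)OCCO1 | intermediate
18 | 4-tert-butyl 2-ethyl (2S,3R,4S)-3-[(1S)-3-{[2-(2-bromoprop-2-en-1-yl)-1,3-dioxolan-2-yl]methyl}-1-hydroxybut-3-en-1-yl]-5-oxooxolane-2,4-dicarboxylate | CCOC(=O)[C@H]1OC(=O)[C@@H](C(=O)OC(C)(C)C)[C@@H]1[C@@H](O)CC(=C)CC2(CC(Br)=C)OCCO2 | intermediate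
19 | tigloyl chloride, (2E)-2-methylbut-2-enoyl chloride | C/C=C(\C)C(=O)Cl | starting material
20 | 4-tert-butyl 2-ethyl (2S,3R,4S)-3-A-5-oxooxolane-2,4-dicarboxylate | CCOC(=O)[C@H]1OC(=O)[C@@H](C(=O)OC(C)(C)C)[C@@H]1[C@@H](OC(=O)/C(C)=C/C)CC(=C)CC2(CC(Br)=C)OCCO2 | intermediate
21 | tert-butyl (3S,4R,5S)-4-A-5-(hydroxymethyl)-2-oxooxolane-3-carboxylate | OC[C@H]1OC(=O)[C@@H](C(=O)OC(C)(C)C)[C@@H]1[C@@H](OC(=O)/C(C)=C/C)CC(=C)CC2(CC(Br)=C)OCCO2 | intermediate
22 | trimethylsilyl (3S,4R,5S)-4-A-2-oxo-5-{[(trimethylsilyl)oxy]methyl}oxolane-3-carboxylate | C[Si](C)(C)OC[C@H]1OC(=O)[C@@H](C(=O)O[Si](C)(C)C)[C@@H]1[C@@H](OC(=O)/C(C)=C/C)CC(=C)CC2(CC(Br)=C)OCCO2 | intermediate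
23 | (3R,4R,5S)-4-A-5-(hydroxymethyl)-2-oxooxolane-3-carboxylic acid | OC[C@H]1OC(=O)[C@@H](C(=O)O)[C@@H]1[C@@H](OC(=O)/C(C)=C/C)CC(=C)CC2(CC(Br)=C)OCCO2 | intermediate
24 | formaldehyde | C=O | starting material
25 | (4R,5S)-4-A-3-[(diethylamino)methyl]-5-(hydroxymethyl)-2-oxooxolane-3-carboxylic acid (both C3 epimers) | OC[C@H]1OC(=O)C(CN(CC)CC)(C(=O)O)[C@@H]1[C@@H](OC(=O)/C(C)=C/C)CC(=C)CC2(CC(Br)=C)OCCO2 | intermediate
26 | (4R,5S)-4-A-5-(hydroxymethyl)-3-methylideneoxolan-2-one | OC[C@H]1OC(=O)C(=C)[C@@H]1[C@@H](OC(=O)/C(C)=C/C)CC(=C)CC2(CC(Br)=C)OCCO2 | intermediate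
27 | (2S,3R)-3-A-4-methylidene-5-oxooxolane-2-carbaldehyde | O=C[C@H]1OC(=O)C(=C)[C@@H]1[C@@H](OC(=O)/C(C)=C/C)CC(=C)CC2(CC(Br)=C)OCCO2 | intermediate
28 | (5S,6S,7R,8S)-5-hydroxy-8-(tigloyloxy)germacra-4(15),10(14),11(13)-trien-12,6-olide with C2 as its 1,3-dioxolane ketal | C=C1C[C@H](OC(=O)/C(C)=C/C)[C@H]2C(=C)C(=O)O[C@@H]2[C@@H](O)C(=C)CC3(C1)OCCO3 | intermediate
29 | CNP0307443.2, (2S,5S,6S,7R,8S)-2,5-epoxy-2-hydroxy-8-(tigloyloxy)germacra-4(15),10(14),11(13)-trien-12,6-olide | C=C1C[C@H](OC(=O)/C(C)=C/C)[C@H]2C(=C)C(=O)O[C@@H]2[C@H]2O[C@@](O)(C1)CC2=C | target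

**Step count.** Total: 17 steps. Longest linear sequence: 14 steps (1–6 and 10–17); the ketal fragment 17 takes 3 steps (7–9).

**Steps most likely to fail, most critical first.**

Step 16, the ring closure. The addition of the alkenylchromium to the C5 aldehyde may show poor or reversed facial selectivity, because the strained 10-membered transition state, not a simple acyclic model, decides the face. The fallback resets C5 by redox chemistry instead of by C–C bond formation. It sets out from 27: the cyclisation is accepted whatever its C5 outcome, and the (5R)-epimer of 28, alcohol F1, is oxidised with Dess–Martin periodinane to the macrocyclic C5 enone F2. Corey–Bakshi–Shibata reduction of F2 ((S)-2-methyl-CBS-oxazaborolidine, catecholborane, toluene, −78 °C; the α-branched alkenyl group taken as the large substituent, no conjugate reduction of the lactone methylene) returns to the route at 28.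

Step 3, the key step. The catalyst may reduce the matched C7 enantiomer to the hydroxy ester that lactonises to the C6/C7-cis ring, so that kinetic control gives the wrong relative configuration. The fallback puts C6 under thermodynamic control. It sets out from 5: the catalyst RuCl(p-cymene)(TsDPEN), with the enantiomer chosen instead for the R configuration at C6, would then deliver C7 as required in the cis lactone 4-tert-butyl 2-ethyl (2R,3S,4S)-3-(furan-2-yl)-5-oxooxolane-2,4-dicarboxylate F4, and DBU in CH2Cl2 epimerises the ester-bearing C6 to the all-trans lactone, returning at 7.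

Step 10, the allylation. Facial discrimination of the C8 aldehyde between its two similar ring neighbours may be insufficient, giving mainly or partly the 8R carbinol. The fallback is a stereoinvertive esterification. It sets out from 10 and 17: the (8R)-epimer of 18, alcohol F3, is isolated and treated with tiglic acid, PPh3 and DIAD in toluene (Mitsunobu reaction, inversion at C8), which returns to the route at 20, so both allylation epimers converge.

Further compounds
F1 | step 16 | (5R,6S,7R,8S)-5-hydroxy-8-(tigloyloxy)germacra-4(15),10(14),11(13)-trien-12,6-olide C2 1,3-dioxolane ketal (C5 epimer of 28) | C=C1C[C@H](OC(=O)/C(C)=C/C)[C@H]2C(=C)C(=O)O[C@@H]2[C@H](O)C(=C)CC3(C1)OCCO3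
F2 | step 16 | (6S,7R,8S)-5-oxo-8-(tigloyloxy)germacra-4(15),10(14),11(13)-trien-12,6-olide C2 1,3-dioxolane ketal | C=C1C[C@H](OC(=O)/C(C)=C/C)[C@H]2C(=C)C(=O)O[C@@H]2C(=O)C(=C)CC3(C1)OCCO3
F3 | step 10 | 4-tert-butyl 2-ethyl (2S,3R,4S)-3-[(1R)-3-{[2-(2-bromoprop-2-en-1-yl)-1,3-dioxolan-2-yl]methyl}-1-hydroxybut-3-en-1-yl]-5-oxooxolane-2,4-dicarboxylate (C8 epimer of 18) | CCOC(=O)[C@H]1OC(=O)[C@@H](C(=O)OC(C)(C)C)[C@@H]1[C@H](O)CC(=C)CC2(CC(Br)=C)OCCO2
F4 | step 3 | 4-tert-butyl 2-ethyl (2R,3S,4S)-3-(furan-2-yl)-5-oxooxolane-2,4-dicarboxylate | CCOC(=O)[C@@H]1OC(=O)[C@@H](C(=O)OC(C)(C)C)[C@@H]1c1ccco1
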